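**Plan**
- Retrosynthesis first cuts the two ester C–O bonds (isovalerate on the butynyl chain, senecioate on the CH2O group of ring A), then ring A itself at S–C5 and C2–C3, and last the C(sp)–C(sp2) bond between ring B and the chain.
- The feature that allows this: the CH2O carbon sits on C2 of ring A, next to sulfur, so it can enter as the ester carbon of a thioglycolate whose α-carbon becomes C2; ring A then closes at carbon (C2–C3) by aldol condensation.
- Forward: silylated but-3-yn-1-ol is joined to purchased ring B (2-acetyl-5-bromothiophene), and the acetyl group is turned into a β-chloroacrolein.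
- Ring A is then annulated with methyl sulfanylacetate. The C2 ester is reduced to CH2OH and senecioylated; the chain hydroxyl is unmasked and isovalerylated.
- Stereochemistry: the target has no stereocentre and no stereogenic double bond; the Z geometry of the chloroenal is transient and disappears in the annulation.

Key step: step 4

Remark: the chloroenal 6 is drawn as the Z isomer normally favoured by chloroformylation of aryl methyl ketones; any E isomer can be carried along, because addition–elimination at the β-carbon lets both converge on the same thiophene.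

**Route**

Step 1
Reactants: 1 but-3-yn-1-ol
Product: 2 tert-butyl(but-3-yn-1-yloxy)diphenylsilane
Conditions: TBDPSCl (1.05 equiv), imidazole (2 equiv), DMF, 0 °C → rt
Reagents that add atoms: tert-butyl(chloro)diphenylsilane, CC(C)(C)[Si](Cl)(c1ccccc1)c1ccccc1
Why: Imidazole-promoted silyl ether formation on an unhindered primary alcohol; the TBDPS group is chosen because it should withstand the chloroiminium/POCl3 medium, carbonate in DMF and i-Bu2AlH used later.

Step 2
Reactants: 2 tert-butyl(but-3-yn-1-yloxy)diphenylsilane; 3 1-(5-bromothiophen-2-yl)ethanone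
Product: 4 1-{5-[4-(tert-butyldiphenylsilyloxy)but-1-yn-1-yl]thiophen-2-yl}ethanone
Conditions: Pd(PPh3)2Cl2 (2 mol %), CuI (4 mol %), Et3N, THF, rt → 45 °C
Reagents that add atoms: none
Why: Sonogashira coupling of a terminal alkyne with an acyl-activated 2-bromothiophene, a substrate class in which oxidative addition is easy and the ketone is a spectator.

Step 3
Reactants: 4 1-{5-[4-(tert-butyldiphenylsilyloxy)but-1-yn-1-yl]thiophen-2-yl}ethanone
Product: 6 (2Z)-3-chloro-3-{5-[4-(tert-butyldiphenylsilyloxy)but-1-yn-1-yl]thiophen-2-yl}prop-2-enal, via chlorovinyl iminium salt 5 (not isolated)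
Conditions: POCl3 (3 equiv), DMF, 0 °C → 50 °C; then ice, aq. NaOAc
Reagents that add atoms: N,N-dimethylformamide, CN(C)C=O (formyl CH); phosphoryl chloride, O=P(Cl)(Cl)Cl (chlorine); water, O (aldehyde oxygen)
Why: Vilsmeier–Haack–Arnold chloroformylation, in which the enol of the methyl ketone is formylated by the chloroiminium salt, the enaminone oxygen is activated and replaced by chloride to give iminium 5, and aqueous acetate hydrolyses 5 to the chloroenal with chlorine cis to CHO, while the acyl-deactivated thiophene, the alkyne and the hindered silyl ether are expected to remain untouched.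

Step 4
Reactants: 6 (2Z)-3-chloro-3-{5-[4-(tert-butyldiphenylsilyloxy)but-1-yn-1-yl]thiophen-2-yl}prop-2-enal; 7 methyl sulfanylacetate
Product: 10 methyl 5'-[4-(tert-butyldiphenylsilyloxy)but-1-yn-1-yl]-2,2'-bithiophene-5-carboxylate, via sulfanyl enal 8 (not isolated), via hydroxydihydrothiophene aldol 9 (not isolated)
Conditions: 7 (1.2 equiv), K2CO3 (2.5 equiv), DMF, rt → 60 °C
Reagents that add atoms: none
Why: The thiolate of 7 adds to the chlorine-bearing β-carbon of the enal and chloride is expelled (addition–elimination), forming the S–C5 bond and sulfanyl enal 8. Carbonate then deprotonates the methylene flanked by sulfur and the ester, and this carbanion attacks the aldehyde carbon in a 5-exo-trig aldol closure that forms the C2–C3 bond and gives 9; loss of water aromatizes ring A. The closest known reaction type is the Fiesselmann-type condensation of β-chloro-β-arylacroleins with thioglycolate esters to give 5-arylthiophene-2-carboxylates. No stereocentre results, since the two sp3 centres of 9 are erased on dehydration. The step needs regiocontrol and chemoselectivity over the alkyne: sulfur can enter only at the carbon that carries chlorine and ring B, the ester α-carbon can reach only the aldehyde, and the unactivated aryl alkyne should not accept thiolate at this temperature. The silyl ether and the methyl ester are expected to tolerate carbonate in DMF.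

Step 5
Reactants: 10 methyl 5'-[4-(tert-butyldiphenylsilyloxy)but-1-yn-1-yl]-2,2'-bithiophene-5-carboxylate
Product: 11 {5'-[4-(tert-butyldiphenylsilyloxy)but-1-yn-1-yl]-2,2'-bithiophen-5-yl}methanol
Conditions: i-Bu2AlH (2.5 equiv), CH2Cl2, −78 → 0 °C; then aq. potassium sodium tartrate
Reagents that add atoms: none
Why: Reduction of an aromatic ester to the primary alcohol with excess i-Bu2AlH, conditions under which the internal alkyne is not hydroaluminated and the silyl ether is inert.

Step 6
Reactants: 11 {5'-[4-(tert-butyldiphenylsilyloxy)but-1-yn-1-yl]-2,2'-bithiophen-5-yl}methanol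
Product: 12 {5'-[4-(tert-butyldiphenylsilyloxy)but-1-yn-1-yl]-2,2'-bithiophen-5-yl}methyl 3-methylbut-2-enoate
Conditions: 3-methylbut-2-enoic acid (1.3 equiv), DCC (1.3 equiv), DMAP (0.1 equiv), CH2Cl2, 0 °C → rt
Reagents that add atoms: 3-methylbut-2-enoic acid, CC(C)=CC(=O)O
Why: Steglich esterification, which acylates the acid-sensitive thienylmethyl alcohol under neutral conditions and avoids the acid chloride/amine combination that tends to move the double bond out of conjugation through a vinylketene.

Step 7
Reactants: 12 {5'-[4-(tert-butyldiphenylsilyloxy)but-1-yn-1-yl]-2,2'-bithiophen-5-yl}methyl 3-methylbut-2-enoate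
Product: 13 [5'-(4-hydroxybut-1-yn-1-yl)-2,2'-bithiophen-5-yl]methyl 3-methylbut-2-enoate
Conditions: Bu4NF (1.5 equiv), AcOH (1.5 equiv), THF, 0 °C → rt
Reagents that add atoms: none
Why: Fluoride-driven cleavage of the Si–O bond, buffered with acetic acid so that the liberated alkoxide is protonated at once and cannot cleave or transfer the senecioate.

Step 8
Reactants: 13 [5'-(4-hydroxybut-1-yn-1-yl)-2,2'-bithiophen-5-yl]methyl 3-methylbut-2-enoate
Product: 14 {5'-[4-(3-methylbutanoyloxy)but-1-yn-1-yl]-2,2'-bithiophen-5-yl}methyl 3-methylbut-2-enoate (CNP0114739.0)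
Conditions: 3-methylbutanoyl chloride (1.3 equiv), pyridine (3 equiv), DMAP (0.05 equiv), CH2Cl2, 0 °C → rt
Reagents that add atoms: 3-methylbutanoyl chloride, CC(C)CC(=O)Cl
Why: Pyridine/DMAP-mediated acylation of the only free hydroxyl group with a saturated acid chloride, which leaves the existing conjugated ester untouched.

**Compound list**

1 | but-3-yn-1-ol | C#CCCO | starting material
2 | tert-butyl(but-3-yn-1-yloxy)diphenylsilane | C#CCCO[Si](c1ccccc1)(c1ccccc1)C(C)(C)C | intermediate
3 | 1-(5-bromothiophen-2-yl)ethanone | CC(=O)c1ccc(Br)s1 | starting material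
4 | 1-{5-[4-(tert-butyldiphenylsilyloxy)but-1-yn-1-yl]thiophen-2-yl}ethanone | CC(=O)c1ccc(C#CCCO[Si](c2ccccc2)(c2ccccc2)C(C)(C)C)s1 | intermediate
5 | N-[(2Z)-3-chloro-3-{5-[4-(tert-butyldiphenylsilyloxy)but-1-yn-1-yl]thiophen-2-yl}prop-2-en-1-ylidene]-N-methylmethanaminium dichlorophosphate | C[N+](C)=C/C=C(\Cl)c1ccc(C#CCCO[Si](c2ccccc2)(c2ccccc2)C(C)(C)C)s1.[O-]P(=O)(Cl)Cl | intermediate (not isolated)
6 | (2Z)-3-chloro-3-{5-[4-(tert-butyldiphenylsilyloxy)but-1-yn-1-yl]thiophen-2-yl}prop-2-enal | O=C/C=C(\Cl)c1ccc(C#CCCO[Si](c2ccccc2)(c2ccccc2)C(C)(C)C)s1 | intermediate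
7 | methyl sulfanylacetate | COC(=O)CS | starting material
8 | methyl {[(1Z)-1-{5-[4-(tert-butyldiphenylsilyloxy)but-1-yn-1-yl]thiophen-2-yl}-3-oxoprop-1-en-1-yl]sulfanyl}acetate | COC(=O)CS/C(=C\C=O)c1ccc(C#CCCO[Si](c2ccccc2)(c2ccccc2)C(C)(C)C)s1 | intermediate (not isolated)
9 | methyl 5-{5-[4-(tert-butyldiphenylsilyloxy)but-1-yn-1-yl]thiophen-2-yl}-3-hydroxy-2,3-dihydrothiophene-2-carboxylate (mixture of diastereomers) | COC(=O)C1SC(=CC1O)c1ccc(C#CCCO[Si](c2ccccc2)(c2ccccc2)C(C)(C)C)s1 | intermediate (not isolated)
10 | methyl 5'-[4-(tert-butyldiphenylsilyloxy)but-1-yn-1-yl]-2,2'-bithiophene-5-carboxylate | COC(=O)c1ccc(-c2ccc(C#CCCO[Si](c3ccccc3)(c3ccccc3)C(C)(C)C)s2)s1 | intermediate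
11 | {5'-[4-(tert-butyldiphenylsilyloxy)but-1-yn-1-yl]-2,2'-bithiophen-5-yl}methanol | OCc1ccc(-c2ccc(C#CCCO[Si](c3ccccc3)(c3ccccc3)C(C)(C)C)s2)s1 | intermediate
12 | {5'-[4-(tert-butyldiphenylsilyloxy)but-1-yn-1-yl]-2,2'-bithiophen-5-yl}methyl 3-methylbut-2-enoate | CC(C)=CC(=O)OCc1ccc(-c2ccc(C#CCCO[Si](c3ccccc3)(c3ccccc3)C(C)(C)C)s2)s1 | intermediate
13 | [5'-(4-hydroxybut-1-yn-1-yl)-2,2'-bithiophen-5-yl]methyl 3-methylbut-2-enoate | CC(C)=CC(=O)OCc1ccc(-c2ccc(C#CCCO)s2)s1 | intermediate
14 | {5'-[4-(3-methylbutanoyloxy)but-1-yn-1-yl]-2,2'-bithiophen-5-yl}methyl 3-methylbut-2-enoate | CC(C)=CC(=O)OCc1ccc(-c2ccc(C#CCCOC(=O)CC(C)C)s2)s1 | target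

**Step count**

Total steps: 8. Longest linear sequence: 8 steps (1 → 14).

**Steps most likely to fail**

Step 3. The chloroiminium/POCl3 medium may hydrochlorinate the alkyne, or strip or formylate the silyl ether, before the acetyl group is fully converted. The fallback moves the acidic step ahead of the alkyne. It sets out from 3, which is chloroformylated (POCl3, DMF) to (2Z)-3-(5-bromothiophen-2-yl)-3-chloroprop-2-enal F1. The same thioglycolate annulation with 7 (K2CO3, DMF) then gives methyl 5'-bromo-2,2'-bithiophene-5-carboxylate F2. Sonogashira coupling of F2 with 2 (Pd(PPh3)2Cl2, CuI, Et3N, THF, 60 °C) comes back to the route at 10.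

Step 4. The sequence may stall at the open-chain sulfanyl enal, thiolate may add across the alkyne, or the base may erode the ester. The fallback builds the ring A–ring B bond by cross-coupling instead of annulation. It sets out from 2, which is coupled at the iodide of 2-bromo-5-iodothiophene (Pd(PPh3)2Cl2, CuI, Et3N, rt) to give {[4-(5-bromothiophen-2-yl)but-3-yn-1-yl]oxy}(tert-butyl)diphenylsilane F3. Suzuki–Miyaura coupling of F3 with [5-(methoxycarbonyl)thiophen-2-yl]boronic acid (Pd(dppf)Cl2, K3PO4, dioxane/water, 80 °C) comes back to the route at 10.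

Step 6. The acyl-transfer intermediate may lose a γ-proton and deliver the deconjugated 3-methylbut-3-enoate, rearrange to an N-acylurea, or the electron-rich thienylmethyl alcohol may ionise. The fallback activates the alcohol instead of the acid. It sets out from 11, which under Mitsunobu conditions (3-methylbut-2-enoic acid, PPh3, diisopropyl azodicarboxylate, THF, 0 °C) is O-alkylated by the carboxylate and comes back to the route directly at 12; no new compound arises on this detour (F0).

**Further compounds**

F1 | step 3 | (2Z)-3-(5-bromothiophen-2-yl)-3-chloroprop-2-enal | O=C/C=C(\Cl)c1ccc(Br)s1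
F2 | step 3 | methyl 5'-bromo-2,2'-bithiophene-5-carboxylate | COC(=O)c1ccc(-c2ccc(Br)s2)s1
F3 | step 4 | {[4-(5-bromothiophen-2-yl)but-3-yn-1-yl]oxy}(tert-butyl)diphenylsilane | Brc1ccc(C#CCCO[Si](c2ccccc2)(c2ccccc2)C(C)(C)C)s1
F0 | step 6 | none | none
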